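**Retrosynthetic overview**

1. The target is a depsidone: ring A (C-7a to C-11a; 8-Me, 10-OMe, 11-CHO) and ring B (C-3a to C-12b, carrying the C-1 lactol/C-3 lactone) are joined by a seven-membered 1,4-dioxepin-5-one ring, made of the ester C-7(=O)–O-6 and the ether C-11a–O-12–C-12a, in which both ether carbons carry two ortho substituents.
2. Key disconnection: the dioxepinone is unfolded to benzophenone 13 (C-7 bonded to C-12a). Oxidative dearomatisation of ring B forms the O-12–C-12a bond as a spiro-benzofuranone; a 1,3 C→O shift of C-7 from C-12a to O-6 then expands the five-membered ring to the seven-membered ring and rearomatises ring B.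
3. 13 ⇐ aryllithium of bromophthalide pseudo-ester 6 + aldehyde 7 (bond C-7–C-12a), then oxidation, ortho-formylation (C-11 CHO) and debenzylation; 6 ⇐ 3,5-bis(benzyloxy)benzaldehyde 1, whose CHO carbon becomes C-1 (2,6-dibromination, acetal, Li/CO2).
4. C-1, the only stereocentre, is set last: acid-equilibrated (R)-1-phenylethyl acetal 17, (1S)-epimer isolated with recycling, then neutral hydrogenolysis.
5. Ring order: γ-lactone (phthalide) → transient spiro-furanone → dioxepinone.

Key step: step 8

Assumption: C-1 is a lactol carbon that can epimerise in solution by ring–chain tautomerism; it is therefore fixed as an acetal and freed only in the last step, without acid or base, and the product is isolated as a solid.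

Intermediates 6–13 are numbered as 2-benzofuran-1(3H)-ones (phthalides); 15, 17 and 18 as 7H-isobenzofuro[4,5-b][1,4]benzodioxepines.

**Route**

Step 1
Reactants: 1 3,5-bis(benzyloxy)benzaldehyde
Product: 2 3,5-bis(benzyloxy)-2,6-dibromobenzaldehyde
Conditions: NBS (2.2 equiv), MeCN, 0 → 45 °C
Reagents that add atoms: N-bromosuccinimide O=C1CCC(=O)N1Br
Why: Electrophilic aromatic bromination should go twice to C-2 and C-6, each ortho to one benzyloxy group and para to the other, and not to C-4, which lies between the two benzyloxy groups.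

Step 2
Reactants: 2 3,5-bis(benzyloxy)-2,6-dibromobenzaldehyde
Product: 3 1,5-bis(benzyloxy)-2,4-dibromo-3-(dimethoxymethyl)benzene
Conditions: HC(OMe)3 (5 equiv), MeOH, TsOH·H2O (5 mol %), reflux
Reagents that add atoms: trimethyl orthoformate COC(OC)OC; methanol CO
Why: Acid-catalysed acetalisation with orthoformate as water scavenger masks the aldehyde for the organolithium step and keeps the future C-1 at the aldehyde oxidation level.

Step 3
Reactants: 3 1,5-bis(benzyloxy)-2,4-dibromo-3-(dimethoxymethyl)benzene
Product: 6 rac-5,7-bis(benzyloxy)-4-bromo-3-methoxy-2-benzofuran-1(3H)-one, via aryllithium 4 (not isolated), via acetal acid 5 (not isolated)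
Conditions: n-BuLi (1.05 equiv), THF, −78 °C; CO2 (g), −78 °C → rt; cold 1 M HCl to pH 3; then CSA (5 mol %), CH2Cl2, rt
Reagents that add atoms: carbon dioxide O=C=O
Why: Bromine–lithium exchange at one of two equivalent C–Br bonds, carboxylation, and acid-catalysed lactonisation of the acid onto the neighbouring dimethyl acetal should give the 3-methoxyphthalide (pseudo-ester), whose acetal centre forms racemic and is equilibrated in step 9.

Step 4
Reactants: 6 rac-5,7-bis(benzyloxy)-4-bromo-3-methoxy-2-benzofuran-1(3H)-one; 7 2-hydroxy-4-methoxy-6-methylbenzaldehyde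
Product: 10 5,7-bis(benzyloxy)-4-[hydroxy(2-hydroxy-4-methoxy-6-methylphenyl)methyl]-3-methoxy-2-benzofuran-1(3H)-one (racemic diastereomer mixture), via lithium phenolate 8 (not isolated), via aryllithium 9 (not isolated)
Conditions: 7 (1.3 equiv), LiHMDS (1.35 equiv), THF, −78 °C; separately 6 added to n-BuLi (1.05 equiv), THF, −100 °C, 5 min; phenolate solution added, −100 → −30 °C; AcOH quench at −78 °C
Reagents that add atoms: none
Why: Halogen–lithium exchange at −100 °C with inverse addition should outrun attack on the lactone, and 1,2-addition of the aryllithium to the aldehyde (phenol masked as its lithium salt) is the standard entry to tetra-ortho-substituted benzophenones; the carbinol centre forms unselectively and is removed in step 5.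

Step 5
Reactants: 10 5,7-bis(benzyloxy)-4-[hydroxy(2-hydroxy-4-methoxy-6-methylphenyl)methyl]-3-methoxy-2-benzofuran-1(3H)-one
Product: 11 rac-5,7-bis(benzyloxy)-4-(2-hydroxy-4-methoxy-6-methylbenzoyl)-3-methoxy-2-benzofuran-1(3H)-one
Conditions: DDQ (1.1 equiv), CH2Cl2, 0 °C → rt
Reagents that add atoms: none
Why: DDQ dehydrogenation of an electron-rich diaryl carbinol (hydride abstraction assisted by ortho/para oxygen donors on both rings) should tolerate the unactivated benzyl ethers, the acetal and the free phenol.

Step 6
Reactants: 11 rac-5,7-bis(benzyloxy)-4-(2-hydroxy-4-methoxy-6-methylbenzoyl)-3-methoxy-2-benzofuran-1(3H)-one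
Product: 12 rac-3-[5,7-bis(benzyloxy)-3-methoxy-1-oxo-1,3-dihydro-2-benzofuran-4-carbonyl]-2-hydroxy-6-methoxy-4-methylbenzaldehyde
Conditions: MgCl2 (3 equiv), Et3N (7 equiv), (CH2O)n (10 equiv), MeCN, 80 °C; dilute HCl work-up
Reagents that add atoms: paraformaldehyde (as formaldehyde) C=O
Why: Magnesium-mediated ortho-formylation (Casnati–Skattebøl reaction) formylates only a free phenol and only ortho to it, and the single free ortho position of the single free phenol is the carbon between OH and OMe.

Step 7
Reactants: 12 rac-3-[5,7-bis(benzyloxy)-3-methoxy-1-oxo-1,3-dihydro-2-benzofuran-4-carbonyl]-2-hydroxy-6-methoxy-4-methylbenzaldehyde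
Product: 13 rac-3-(5,7-dihydroxy-3-methoxy-1-oxo-1,3-dihydro-2-benzofuran-4-carbonyl)-2-hydroxy-6-methoxy-4-methylbenzaldehyde
Conditions: H2 (1 atm), 10% Pd/C, EtOAc, rt, stopped at full debenzylation
Reagents that add atoms: none
Why: Hydrogenolysis of the two aryl benzyl ethers should be much faster than reduction of the hydrogen-bonded, doubly ortho-substituted aldehyde or the hindered diaryl ketone, and the methyl acetal is inert.

Step 8
Reactants: 13 rac-3-(5,7-dihydroxy-3-methoxy-1-oxo-1,3-dihydro-2-benzofuran-4-carbonyl)-2-hydroxy-6-methoxy-4-methylbenzaldehyde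
Product: 15 rac-4-hydroxy-1,10-dimethoxy-8-methyl-3,7-dioxo-1,3-dihydro-7H-isobenzofuro[4,5-b][1,4]benzodioxepine-11-carbaldehyde, via spiro-dienone 14 (not isolated)
Conditions: PhI(OAc)2 (1.0 equiv, portionwise), (CF3)2CHOH–CH2Cl2 (1:4), −20 °C; then solvent exchange to toluene, 80 °C
Reagents that add atoms: none
Why: The iodine(III) reagent oxidises the resorcinol ring B by two electrons, the positive charge develops at phthalide C-4 (para to the 7-OH, ortho to the 5-OH), and the ring-A phenol oxygen adds there ipso in a 5-exo-trig closure, so that this dearomatising spirocyclisation forms the fully ortho-substituted O–C(aryl) bond (future O-12–C-12a) as benzofuran-3-one 14. 14 is a non-enolisable 2-acylcyclohexa-2,4-dienone, and on warming its acyl carbon should migrate from the spiro carbon to the adjacent oxygen (1,3 C→O acyl shift, by ionisation to an acylium/phenolate pair stabilised by the para-methoxy and ortho-aryloxy groups or through a four-centre transition state), which rearomatises ring B and converts the five-membered ring into the seven-membered lactone (7-membered closure at O-6–C-7). The closest known reaction type is the oxidative cyclisation of 2,2′-dihydroxybenzophenones to spiro grisadienediones and their thermal isomerisation to depsidones, together with iodine(III)-mediated para-spirocyclisation of phenols. No stereocentre is created, since the spiro centre is lost again and the racemic C-1 acetal is untouched. The step needs ring B and not ring A to be dearomatised, which is secured because only ring B has a free OH para to the ketone-bearing carbon, whereas the ring-A phenol carries two ortho acyl groups and only a methoxy group in that position. It also needs the product phenol (a para-aryloxyphenol) to be spared, which is secured by consuming exactly one equivalent of oxidant at −20 °C before the shift is completed thermally.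

Step 9
Reactants: 15 rac-4-hydroxy-1,10-dimethoxy-8-methyl-3,7-dioxo-1,3-dihydro-7H-isobenzofuro[4,5-b][1,4]benzodioxepine-11-carbaldehyde; 16 (R)-1-phenylethanol
Product: 17 (1S)-4-hydroxy-10-methoxy-8-methyl-3,7-dioxo-1-[(1R)-1-phenylethoxy]-1,3-dihydro-7H-isobenzofuro[4,5-b][1,4]benzodioxepine-11-carbaldehyde
Conditions: 16 (3 equiv), CSA (10 mol %), toluene, 5 Å MS, 60 °C; (1S,1′R)-epimer isolated by crystallisation or chromatography, (1R,1′R)-epimer returned to the same conditions
Reagents that add atoms: none
Why: Acid-catalysed alkoxy exchange of a 3-alkoxyphthalide (pseudo-ester transacetalisation, driven by removal of methanol) gives two C-1 epimers that interconvert through the lactol oxocarbenium ion under the same conditions, so isolating the (1S,1′R)-epimer and recycling the other converges the material on 17 (auxiliary-based, stereoconvergent setting of C-1).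

Step 10
Reactants: 17 (1S)-4-hydroxy-10-methoxy-8-methyl-3,7-dioxo-1-[(1R)-1-phenylethoxy]-1,3-dihydro-7H-isobenzofuro[4,5-b][1,4]benzodioxepine-11-carbaldehyde
Product: 18 (1S)-1,4-dihydroxy-10-methoxy-8-methyl-3,7-dioxo-1,3-dihydro-7H-isobenzofuro[4,5-b][1,4]benzodioxepine-11-carbaldehyde
Conditions: H2 (1 atm), 10% Pd/C, EtOAc, 15 °C, stopped at full conversion; filtration, evaporation below 25 °C, crystallisation from EtOAc–heptane
Reagents that add atoms: none
Why: Hydrogenolysis cleaves the benzylic C–O bond of the auxiliary (its unhindered phenyl ring binds to palladium, the fully substituted ring B does not) and releases the lactol OH without breaking a bond to C-1 and without acid or base, so the S configuration from step 9 should be retained.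

**Compound list**

1 | 3,5-bis(benzyloxy)benzaldehyde | O=Cc1cc(OCc2ccccc2)cc(OCc2ccccc2)c1 | starting material
2 | 3,5-bis(benzyloxy)-2,6-dibromobenzaldehyde | O=Cc1c(Br)c(OCc2ccccc2)cc(OCc2ccccc2)c1Br | intermediate
3 | 1,5-bis(benzyloxy)-2,4-dibromo-3-(dimethoxymethyl)benzene | COC(OC)c1c(Br)c(OCc2ccccc2)cc(OCc2ccccc2)c1Br | intermediate
4 | [2,4-bis(benzyloxy)-5-bromo-6-(dimethoxymethyl)phenyl]lithium | COC(OC)c1c(Br)c(OCc2ccccc2)cc(OCc2ccccc2)c1[Li] | intermediate
5 | 2,4-bis(benzyloxy)-5-bromo-6-(dimethoxymethyl)benzoic acid | COC(OC)c1c(Br)c(OCc2ccccc2)cc(OCc2ccccc2)c1C(=O)O | intermediate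
6 | rac-5,7-bis(benzyloxy)-4-bromo-3-methoxy-2-benzofuran-1(3H)-one | COC1OC(=O)c2c(OCc3ccccc3)cc(OCc3ccccc3)c(Br)c12 | intermediate
7 | 2-hydroxy-4-methoxy-6-methylbenzaldehyde | O=Cc1c(C)cc(OC)cc1O | starting material
8 | lithium 2-formyl-5-methoxy-3-methylphenolate | [Li+].[O-]c1cc(OC)cc(C)c1C=O | intermediate
9 | [5,7-bis(benzyloxy)-3-methoxy-1-oxo-1,3-dihydro-2-benzofuran-4-yl]lithium | [Li]c1c(OCc2ccccc2)cc(OCc2ccccc2)c2c1C(OC)OC2=O | intermediate
10 | 5,7-bis(benzyloxy)-4-[hydroxy(2-hydroxy-4-methoxy-6-methylphenyl)methyl]-3-methoxy-2-benzofuran-1(3H)-one (racemic diastereomer mixture) | COC1OC(=O)c2c(OCc3ccccc3)cc(OCc3ccccc3)c(C(O)c3c(C)cc(OC)cc3O)c12 | intermediate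
11 | rac-5,7-bis(benzyloxy)-4-(2-hydroxy-4-methoxy-6-methylbenzoyl)-3-methoxy-2-benzofuran-1(3H)-one | COC1OC(=O)c2c(OCc3ccccc3)cc(OCc3ccccc3)c(C(=O)c3c(C)cc(OC)cc3O)c12 | intermediate
12 | rac-3-[5,7-bis(benzyloxy)-3-methoxy-1-oxo-1,3-dihydro-2-benzofuran-4-carbonyl]-2-hydroxy-6-methoxy-4-methylbenzaldehyde | COC1OC(=O)c2c(OCc3ccccc3)cc(OCc3ccccc3)c(C(=O)c3c(C)cc(OC)c(C=O)c3O)c12 | intermediate
13 | rac-3-(5,7-dihydroxy-3-methoxy-1-oxo-1,3-dihydro-2-benzofuran-4-carbonyl)-2-hydroxy-6-methoxy-4-methylbenzaldehyde | COC1OC(=O)c2c(O)cc(O)c(C(=O)c3c(C)cc(OC)c(C=O)c3O)c12 | intermediate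
14 | 7′-hydroxy-3′,6-dimethoxy-4-methyl-1′,3,5′-trioxo-1′,3′-dihydro-3H,5′H-spiro[1-benzofuran-2,4′-[2]benzofuran]-7-carbaldehyde (spiro grisadienedione enol, racemic diastereomer mixture) | COC1OC(=O)C2=C1C1(Oc3c(C=O)c(OC)cc(C)c3C1=O)C(=O)C=C2O | intermediate
15 | rac-4-hydroxy-1,10-dimethoxy-8-methyl-3,7-dioxo-1,3-dihydro-7H-isobenzofuro[4,5-b][1,4]benzodioxepine-11-carbaldehyde | COc1cc(C)c2c(c1C=O)Oc1c(cc(O)c3c1C(OC)OC3=O)OC2=O | intermediate
16 | (R)-1-phenylethanol | C[C@@H](O)c1ccccc1 | starting material
17 | (1S)-4-hydroxy-10-methoxy-8-methyl-3,7-dioxo-1-[(1R)-1-phenylethoxy]-1,3-dihydro-7H-isobenzofuro[4,5-b][1,4]benzodioxepine-11-carbaldehyde | COc1cc(C)c2c(c1C=O)Oc1c(cc(O)c3c1[C@@H](O[C@H](C)c1ccccc1)OC3=O)OC2=O | intermediate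
18 | (1S)-1,4-dihydroxy-10-methoxy-8-methyl-3,7-dioxo-1,3-dihydro-7H-isobenzofuro[4,5-b][1,4]benzodioxepine-11-carbaldehyde | COc1cc(C)c2c(c1C=O)Oc1c(cc(O)c3c1[C@@H](O)OC3=O)OC2=O | target

**Step count**

Total steps: 10. Longest linear sequence: 10 (steps 1–10; 7 and 16 enter as purchased materials).

**Steps most likely to fail, with fallbacks**

Step 8 (key step). After the dearomatising C–O bond formation, the acyl group may be captured by the fluoro alcohol or acetic acid, or the dienone may decay on heating, instead of migrating cleanly to the neighbouring oxygen; oxidation may also begin on ring A or continue on the product phenol. The fallback sets out from 13 and comes back at 15. The oxidation is run as in step 8 up to 14, but the thermolysis is replaced by a deliberate hydrolytic retro-Claisen cleavage of the non-enolisable β-diketone (THF–water, NaOAc, rt). This restores ring B and gives the diaryl ether carboxylic acid F1. The seven-membered ring is then closed in a separate operation by carbodiimide lactonisation (DCC, CH2Cl2) of the acid onto the adjacent 5-hydroxyl, which gives 15.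

Step 4. The aryllithium 9 may be consumed by attack on the lactone carbonyl of a second molecule, or by proton transfer from the acidic acetal C-3–H, before it adds to the deactivated phenolate aldehyde. The fallback sets out from 3 and comes back at 10, and inverts the order of the two carbon–carbon bond formations so that no lactone is present during either metalation. Mono bromine–lithium exchange of 3 (n-BuLi, THF, −78 °C) and addition to 8 gives the bromo carbinol F2. F2 is deprotonated twice and exchanged with n-BuLi (3.1 equiv, −78 °C) and carboxylated with CO2 to the hydroxy acid F3. Acid-catalysed closure of the carboxyl group onto the dimethyl acetal (CSA, CH2Cl2) then gives 10.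

Step 9. The exchange may stall at partial conversion, the secondary benzylic alcohol may ionise under the acid, or the two C-1 epimers may prove inseparable, so that no single configuration is passed on to step 10. The fallback sets out from 15 and ends at 18, replacing the auxiliary by a catalytic dynamic kinetic resolution. Aqueous acid hydrolysis of 15 (TFA–water–THF, rt) gives the racemic lactol F4. Its C-1 epimerises through the ring-opened aldehyde acid in the presence of catalytic Et3N, while an (S)-selective hydrolase (subtilisin Carlsberg, 2,2,2-trifluoroethyl butanoate, t-BuOMe) acylates one enantiomer only, giving the configurationally stable (1S)-butanoate F5. The same enzyme then removes the acyl group by butanolysis (n-BuOH, t-BuOMe, 5 °C, no base), which cleaves the acyl–oxygen bond, leaves C-1 untouched and gives 18.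

Further compounds

F1 | step 8 | rac-2-[(5,7-dihydroxy-3-methoxy-1-oxo-1,3-dihydro-2-benzofuran-4-yl)oxy]-3-formyl-4-methoxy-6-methylbenzoic acid | COC1OC(=O)c2c(O)cc(O)c(Oc3c(C=O)c(OC)cc(C)c3C(=O)O)c12
F2 | step 4 | rac-2-{[2,4-bis(benzyloxy)-5-bromo-6-(dimethoxymethyl)phenyl](hydroxy)methyl}-5-methoxy-3-methylphenol | COC(OC)c1c(Br)c(OCc2ccccc2)cc(OCc2ccccc2)c1C(O)c1c(C)cc(OC)cc1O
F3 | step 4 | rac-2,4-bis(benzyloxy)-6-(dimethoxymethyl)-5-[hydroxy(2-hydroxy-4-methoxy-6-methylphenyl)methyl]benzoic acid | COC(OC)c1c(C(=O)O)c(OCc2ccccc2)cc(OCc2ccccc2)c1C(O)c1c(C)cc(OC)cc1O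
F4 | step 9 | rac-1,4-dihydroxy-10-methoxy-8-methyl-3,7-dioxo-1,3-dihydro-7H-isobenzofuro[4,5-b][1,4]benzodioxepine-11-carbaldehyde | COc1cc(C)c2c(c1C=O)Oc1c(cc(O)c3c1C(O)OC3=O)OC2=O
F5 | step 9 | (1S)-11-formyl-4-hydroxy-10-methoxy-8-methyl-3,7-dioxo-1,3-dihydro-7H-isobenzofuro[4,5-b][1,4]benzodioxepin-1-yl butanoate | COc1cc(C)c2c(c1C=O)Oc1c(cc(O)c3c1[C@@H](OC(=O)CCC)OC3=O)OC2=O
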